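Reckon in percent of the electrophile charged, so that target and electrophile stand on one scale.

| flask | electrophile | nucleophile | remark | time |
|---|---|---|---|---|
| dawn | 0.050 M | 0.037 M | run made earlier |  |
| autumn | 0.050 M | 0.15 M | run made earlier |  |
| flask | 0.050 M | 0.0750 M |  | 40 h |

- dawn (time / h: electrophile / %, target / %): 4.00: 72.5, 20.2; 12.0: 55.0, 31.2; 20.0: 48.1, 35.0; 30.0: 45.2, 37.0; 50.0: 43.5, 39.0
- autumn (time / h: electrophile / %, target / %): 10.0: 11.9, 83.5; 20.0: 2.8, 91.7; 30.0: 1.6, 95.9; 40.0: 1.3, 96.4; 50.0: 0.7, 98.3

(scatter of a reading: 0.5 percentage points)

- part of the electrophile that has reacted at 40 h
- share of the unused nucleophile that is free and not bound as protonated nucleophile, at 40 h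

- the numbers in the tables scatter with a standard deviation of 0.5 percentage points
- what has gone from electrophile into another species counts as reacted, even if it can come back
- the earlier runs do not show how much of nucleophile is bound; that part of a forecast is a guess

Read the dawn run first: nucleophile is the limiting reagent there, yet target stops near 39.0%, not near 74.0%, so each target seems to cost two nucleophile. Define the mark T as the target that the nucleophile charge pays for at two per target, an estimate and no bound: in the flask 75.0%, at dawn 37.0%. The autumn run has T at 150%, above what the electrophile charge allows, and target reads 98.3%.

But the dawn balance falls short. Take g, the missing part over the electrophile left, as 0.402, a reading. Split what T leaves in the flask between electrophile and the missing part, with g as their ratio, and my reckoning gives 82.2% reacted.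

The forecast says 81% reacted, a little lower than mine, and 6% free, a guess, on “roughly two nucleophile per target”.

The flask gives 80.4% reacted and 11.0% free.

    electrophile + nucleophile → acid set free + target (k = 2.30 M⁻¹ h⁻¹)
    electrophile ⇌ dormant form (K = 0.390, k = 0.0250 h⁻¹)
    nucleophile + acid set free ⇌ protonated nucleophile, settled at all times (K = 10000 M⁻¹)

At the asked time the flask holds target at 71.5% under T of 75.0%, and electrophile goes to target 0.40 times as fast as to dormant form (forward rate alone), down from 6.9 just after the start. Apply T to the neighbour flask charged with 0.20 M of electrophile: T is 18.7%, and that flask stands at 21.4% target.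

Readings and results are calculated with made-up constants; the scatter is artificial.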